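The data are calculated for an exercise; the scatter is artificial.

Acid set free is conserved in bookkeeping: each electrophile that reacts uses one nucleophile and sets free one acid, which then stands as salt of the base, protonated nucleophile or side product, or stays as acid set free.

| flask | electrophile | free base | solid nucleophile | remark | time |
|---|---|---|---|---|---|
| south-west | 0.20 M | 0.060 M | 0.12 M | run made earlier |  |
| east | 0.20 M | 0.060 M | 0.48 M | run made earlier |  |
| west | 0.20 M | 0.090 M | 0.24 M | run made earlier |  |
| flask | 0.20 M | 0.0600 M | 0.240 M |  | 6.0 d |

- south-west (time / d: electrophile / %, target / %): 0.417: 84, 18; 0.625: 70, 28; 0.833: 61, 37; 1.25: 53, 48; 2.08: 48, 45; 3.00: 43, 41; 5.00: 42, 33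
- east (time / d: electrophile / %, target / %): 0.417: 79, 20; 0.625: 71, 28; 0.833: 58, 38; 1.25: 44, 53; 2.08: 23, 77; 3.00: 0, 89; 5.00: 0, 88
- west (time / d: electrophile / %, target / %): 1.04: 49, 54; 2.08: 15, 77; 3.00: 9, 83; 4.00: 3, 74; 5.00: 1, 68

(scatter of a reading: 2 percentage points)

- solid, in amounts per volume of the solution: solid nucleophile
- what may be going on: electrophile + nucleophile -> acid set free + target; nucleophile + acid set free <-> protonated nucleophile; acid set free + free base <-> salt of the base; acid set free + target -> side product; solid nucleophile <-> nucleophile
- at the start none of the solid nucleophile is in solution
- the earlier runs do not show how much of nucleophile is bound; that part of a forecast is a guess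

- part of the electrophile that has reacted at 6.0 d
- share of free nucleophile in free nucleophile and protonated nucleophile together, at 6.0 d

In fractions of the electrophile charge, let x be the part reacted, v the side product and h the acid set free. Once the free base has become salt and the solid has dissolved, the nucleophile forms left in the flask come to 1.20 − x. The acid balance then gives x = (charged nucleophile + charged base)/(2 × charged electrophile) + (v + h − n − f)/2, with n the free nucleophile and f the free base, both as fractions of the electrophile charge. The first term, 0.750 for the flask, is the equivalence conversion; beyond it, x is carried by the second term.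

The west run has its point at 0.825 and the south-west run at 0.450, and both pass them. Since v is what electrophile and target leave unaccounted for, the west readings give side product growing at 0.115 d⁻¹. The south-west and east runs both read 28% target at 0.625 d on different solid charges, so I borrow the east run's clock for the flask: it reads 77.0% reacted at 2.08 d, near the flask's point, and I take that as the crossing. Taking n and f as small, which is a guess, a steady rate then gives x = 0.975.

The weak link is that steady rate, since target shrinks. Per unit of target, the west readings give 0.152 d⁻¹ and the south-west readings 0.158 d⁻¹. With target at x − v, neglecting h, n and f, integration gives v = 0.387 and my x = 0.944.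

The forecast, reckoned separately, says 95% reacted, a little above mine, and a share of 25% for free nucleophile among free and protonated nucleophile, with “the nucleophile is mostly protonated”.

The flask gives 97.7% reacted and a share of 4.22% for free nucleophile among free and protonated nucleophile.

    electrophile + nucleophile → acid set free + target (k = 15.0 M⁻¹ h⁻¹)
    nucleophile + acid set free ⇌ protonated nucleophile, settled at all times (K = 2300 M⁻¹)
    acid set free + free base ⇌ salt of the base (K = 11000 M⁻¹, k = 27.0 M⁻¹ h⁻¹)
    acid set free + target → side product (k = 0.360 M⁻¹ h⁻¹)
    solid nucleophile ⇌ nucleophile, rate k5*(cs5 - [nucleophile]) while solid is left; crystals form when [nucleophile] > cs5 (solubility = 17.0 mM, k = 0.330 h⁻¹)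

At 6.00 d the flask holds 41.7% side product, 0.00988 M acid set free, 0.00188 M nucleophile and 0.876% of its free base, so the balance gives x = 0.977. In a neighbouring flask, the same but with 0.024 M of free base, the equivalence conversion is 0.660. Its 51.3% side product, 0.0161 M acid set free, 0.00130 M nucleophile and 0.552% of its free base give x = 0.953, and that neighbour stands at 95.3% reacted.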